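(All runs come from a simulation on assumed constants.)

3 questions stand here, and they come down to one decision: which recipe do you charge next for the longer chains, oak or alder?

| setting | south-east | south-west | east | oak | alder |
|---|---|---|---|---|---|
| free monomer | 20 mM | 20 mM | 20 mM | 20 mM | 20 mM |
| transfer agent | 0.60 mM | 0.60 mM | 0.60 mM | 0.600 mM | 0.600 mM |
| initiator | 4.1 mol% | 5.8 mol% | 6.3 mol% | 8.4 mol% | 4 mol% |
| remark | run made earlier | run made earlier | run made earlier |  |  |
| time |  |  |  | 12 h | 12 h |

| run | time / h | monomer in chains / % | free monomer / % |
|---|---|---|---|
| south-east | 0.667 | 8.0 | 89.2 |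
| south-east | 1.33 | 22.2 | 73.3 |
| south-east | 2.50 | 46.0 | 46.7 |
| south-east | 4.00 | 64.7 | 26.9 |
| south-east | 8.00 | 81.7 | 7.9 |
| south-west | 0.667 | 10.6 | 86.9 |
| south-west | 1.33 | 30.1 | 65.7 |
| south-west | 2.50 | 57.0 | 37.0 |
| south-west | 4.00 | 75.5 | 17.5 |
| south-west | 8.00 | 87.9 | 3.1 |
| east | 1.50 | 36.5 | 58.5 |
| east | 3.00 | 67.2 | 26.5 |
| east | 5.00 | 82.6 | 9.9 |
| east | 6.00 | 86.3 | 6.3 |
| east | 8.00 | 89.1 | 2.3 |

(scatter of a reading: 0.3 percentage points)

1. which of the two ends with the longer chains by the average number of monomer units in a chain (chains begun, living or dead) ("neither" if they lie within 10 %) (oak / alder / neither)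
2. average number of monomer units in a chain (chains begun, living or dead) at the end, oak
3. average number of monomer units in a chain (chains begun, living or dead) at the end, alder

- the average divides the monomer in chains by the number of chains begun, living and dead together
- the analysis behind the earlier runs scatters by 0.3 percentage points, standard deviation
- the earlier runs do not show the number of chains; that part of a forecast is a guess

The readings show no chain count, so I reckon one. Oak holds 11.9 free monomer per initiator charged and alder 25.0; call this r, the units per initiator. Suppose each spent initiator begins one chain. The length is then r·y/s, with y the share of free monomer in chains and s the share of initiator spent.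

First round, s is one and y alike in both flasks, so alder's chains come out twice oak's. Now go round again, supposing initiator is spent by meeting free monomer. Late in the runs free monomer decays at 0.323 /h in the south-east run and 0.489 /h in the east run. That ratio of 1.51 follows the loadings' 1.54, so oak's free monomer should last half as long as alder's. If alder spends 70%, a guess I borrow from the forecast, which uses it for both flasks, and oak's initiator decays first-order over that shorter exposure, oak spends 43.6 %. With y from the readings at 8.00 h, the east run for oak and the south-east run for alder, oak reaches 24.3 and alder 29.2, a ratio of 1.20, beyond the 10 % margin. I would charge alder.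

The forecast says neither, with oak at 29 (22 to 31) and alder at 28 (23 to 30), having read the loading as “relative to transfer agent, which is uncertain”.

The flask gives alder: oak 18.9, alder 28.1.

    free monomer + initiator → living end + monomer in chains (k = 22.0 /M/h)
    free monomer + living end → monomer in chains + living end, rate k2*[living end]*[free monomer] (k = 1100 /M/h)
    living end + transfer agent → dead chain (kL = 400 /M/h)
    free monomer → uncatalysed product (k = 0.0350 /h)
    2 living end → dead end (k = 58.0 /M/h)

With the simulated y and s at 12 h, r·y/s returns 18.9 for oak and 28.1 for alder. A flask like alder with 5.0 mM of free monomer keeps r at 25.0, and its y of 30.6 % and s of 58.8 % give a length of 13.0. Ten times the time leaves the length close to where it stood: at 120 h oak stands at 18.9 and alder at 28.0. Oak has not come to rest, though: between 12.0 h and 120 h its living end falls from 0.249 mM to 0.0446 mM, and its transfer agent from 15.6 % to 0.388 % of its charge.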